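No line drawn through the solid substrate readings can answer this, because what has only dissolved counts as not reacted, so you need two times, not one.

| setting | delta | flask |
|---|---|---|
| solid substrate | 0.050 M | 0.050 M |
| acid | 1.5 mM | 1.50 mM |
| scavenger | 0.060 M | 0.0600 M |
| remark | the very flask that is asked about, followed so far |  |
| time |  | 20 h |

delta run (percent of the solid substrate charged)

| time / h | solid substrate / % | target / % |
|---|---|---|
| 0.667 | 85.6 | 1.9 |
| 1.00 | 81.7 | 2.4 |
| 2.00 | 69.2 | 7.1 |
| 3.00 | 60.1 | 10.0 |
| 5.00 | 48.9 | 22.3 |
| 8.00 | 30.8 | 37.8 |

(each reading ± 1 percentage point)

- acid is the free proton; pH is minus the decimal logarithm of its molar concentration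
- amounts and yields of weak acid count idle adduct too
- given per volume of solution although it is solid: solid substrate
- the numbers in the tables scatter by 1 percentage point (one standard deviation)
- steps thought possible: starting material + acid -> weak acid + acid + target; weak acid <-> conjugate base + acid; starting material -> weak acid + target; starting material + weak acid <-> idle adduct; weak acid + scavenger -> scavenged by-product; starting material -> decomposition product; solid substrate <-> starting material
- at the start none of the solid substrate is in solution
- what has only dissolved of solid substrate counts as not reacted

- part of the solid substrate that has reacted (what has only dissolved counts as not reacted) at 20 h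
- pH of the solution at 20 h

Between 5.00 h and 8.00 h of the delta run the solid substrate falls by 0.0603 /h of the charge and the target rises by 0.0517 /h. At the last reading, what is neither solid nor target stands at 31.4%, which I take as the dissolved pool and hold there until the solid has cleared.

clearing time = 13.1 h

lifetime of the pool = 6.08 h

lifetimes after clearing = 1.13

left dissolved = 10.1%, so reacted = 89.9%

The lifetime, pool divided by target rate, is a pseudo-first-order figure for as long as c(acid) stays steady.

The forecast says 89% and pH 2.77, reasoning that “weak acid should be largely removed”.

The flask gives 91.7% and pH 2.82.

    starting material + acid → weak acid + acid + target (k = 73.0 /M/h)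
    weak acid ⇌ conjugate base + acid, settled at all times (K = 7.90 × 10⁻⁶ M)
    starting material → weak acid + target (k = 0.0880 /h)
    starting material + weak acid ⇌ idle adduct, settled at all times (K = 44.0 /M)
    weak acid + scavenger → scavenged by-product (k = 170 /M/h)
    starting material → decomposition product (k = 1.50 × 10⁻⁴ /h)
    solid substrate ⇌ starting material, rate k7*(cs7 - [starting material]) while solid is left; crystals form when [starting material] > cs7 (solubility = 18.0 mM, k = 0.760 /h)

My reckoning left 10.1% dissolved at 20 h, and the flask holds 8.33% as starting material then. Taken as the inverse of the summed rate constants of the two paths from starting material to target, the first multiplied by c(acid), the same lifetime is 5.06 h in this flask, against the 6.08 h read from the delta run. In the neighbour flask, the same recipe with c(acid) = 0.0060 M, the lifetime reckoned in this way is 1.90 h, shorter than in this flask, and that neighbour flask keeps 0.040% of its charge, solid or dissolved, at 20 h.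

The numbers in the tables stem from a simulated flask with constants of no real substance.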